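**Retrosynthetic overview**
- Mururin C is unmasked by acid from a fully protected 2-aryl-3-(diethoxymethyl)benzofuran: CHO as diethyl acetal, catechol as bis-MOM ether, side-chain OH as orthoformate.
- Key disconnection: the furan O1–C2 bond. It is closed by a platinum-catalysed 5-endo oxy-cyclisation of an ortho-alkynylaryl diethyl orthoformate, in which the masked formyl group moves from O1 to C3 in the same event (proposed new step).
- The orthoformate comes from an ortho-alkynylphenol and HC(OEt)3; the alkynylphenol comes from a Sonogashira coupling of an ortho-iodophenol with an arylacetylene.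
- The iodophenol comes from dihydroconiferyl alcohol (ortho-iodination); the arylacetylene comes from 5-hydroxyvanillin (MOM protection, Seyferth–Gilbert homologation).
- Ring order: benzene rings A and B are bought; the furan ring is the only ring formed, in the last step.

Assumption: the target has no stereocentre, stereogenic axis or stereogenic double bond, so it is achiral and no configuration has to be set.

**Step 1**
Reactants: 1 dihydroconiferyl alcohol [4-(3-hydroxypropyl)-2-methoxyphenol]
Product: 2 ortho-iodophenol [4-(3-hydroxypropyl)-2-iodo-6-methoxyphenol]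
Conditions: I2 (1.05 equiv), NaHCO3 (1.5 equiv), THF/H2O 1:1, 0 °C to rt
Reagents that add atoms: iodine, II
Why: Electrophilic aromatic iodination of the phenol/phenoxide, whose oxygen is the strongest director; its para position carries the side chain and one ortho position the OMe, so iodine enters the only free ortho carbon, and the primary alcohol is inert.

**Step 2**
Reactants: 3 5-hydroxyvanillin [3,4-dihydroxy-5-methoxybenzaldehyde]
Product: 4 bis-MOM aldehyde [3-methoxy-4,5-bis(methoxymethoxy)benzaldehyde]
Conditions: MOMCl (3 equiv), K2CO3 (4 equiv), DMF, N2, 0 °C to rt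
Reagents that add atoms: chloromethyl methyl ether (MOMCl), COCCl
Why: Williamson-type O-alkylation of both phenoxides by the reactive alpha-chloro ether (MOM protection); the aldehyde is untouched and the MOM groups are base-stable and acid-labile, as the later steps need.

**Step 3**
Reactants: 4 bis-MOM aldehyde [3-methoxy-4,5-bis(methoxymethoxy)benzaldehyde]
Product: 5 arylacetylene [5-ethynyl-1-methoxy-2,3-bis(methoxymethoxy)benzene]
Conditions: dimethyl (1-diazo-2-oxopropyl)phosphonate (1.3 equiv), K2CO3 (2 equiv), MeOH, 0 °C to rt
Reagents that add atoms: dimethyl (1-diazo-2-oxopropyl)phosphonate, COP(=O)(OC)C(=[N+]=[N-])C(C)=O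
Why: Seyferth–Gilbert homologation in the Ohira–Bestmann variant: methanolysis of the reagent gives the diazomethylphosphonate anion, which adds to the aldehyde, and loss of dimethyl phosphate and N2 with 1,2-hydrogen shift gives the terminal alkyne; electron-rich aryl aldehydes and MOM ethers tolerate these conditions.

**Step 4**
Reactants: 2 ortho-iodophenol [4-(3-hydroxypropyl)-2-iodo-6-methoxyphenol]; 5 arylacetylene [5-ethynyl-1-methoxy-2,3-bis(methoxymethoxy)benzene]
Product: 6 ortho-alkynylphenol [4-(3-hydroxypropyl)-2-methoxy-6-{[3-methoxy-4,5-bis(methoxymethoxy)phenyl]ethynyl}phenol]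
Conditions: PdCl2(PPh3)2 (3 mol%), CuI (5 mol%), Et3N/THF 1:1, degassed, rt
Reagents that add atoms: none
Why: Sonogashira coupling (zerovalent palladium with a copper acetylide) of the aryl iodide, run at room temperature with an amine base so that the free ortho-alkynylphenol is not cyclised to the 3-unsubstituted benzofuran; the free alcohol and the MOM ethers are spectators.

**Step 5**
Reactants: 6 ortho-alkynylphenol [4-(3-hydroxypropyl)-2-methoxy-6-{[3-methoxy-4,5-bis(methoxymethoxy)phenyl]ethynyl}phenol]
Product: 7 bis-orthoformate [2-(diethoxymethoxy)-5-[3-(diethoxymethoxy)propyl]-1-methoxy-3-{[3-methoxy-4,5-bis(methoxymethoxy)phenyl]ethynyl}benzene]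
Conditions: HC(OEt)3 (30 equiv, neat), PPTS (1 mol%), 70 °C, 200 mbar (EtOH distilled off); then Et3N, evaporate, filter through basic alumina
Reagents that add atoms: triethyl orthoformate, CCOC(OCC)OCC
Why: Acid-catalysed transorthoesterification driven by removal of ethanol turns the phenol into an aryl diethyl orthoformate and also caps the side-chain alcohol as an alkyl diethyl orthoformate; ring A has no free ortho or para carbon, so C-formylation cannot compete.

**Step 6**
Reactants: 7 bis-orthoformate [2-(diethoxymethoxy)-5-[3-(diethoxymethoxy)propyl]-1-methoxy-3-{[3-methoxy-4,5-bis(methoxymethoxy)phenyl]ethynyl}benzene]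
Product: 9 Mururin C, via diethyl acetal 8 (not isolated)
Conditions: PtCl2 (5 mol%), 1,5-cyclooctadiene (20 mol%), 4 Å MS, toluene, 30 °C; then evaporate, MeOH/3 M aq. HCl 4:1, 45 °C
Reagents that add atoms: water, O
Why: Proposed new method: divalent platinum activates the alkyne as a pi-acid, the orthoformate-bearing aryl oxygen adds anti in a 5-endo-dig oxy-platination that closes the furan ring through the O1–C2 bond, the resulting oxonium sheds the well-stabilised diethoxycarbenium ion, and the nucleophilic C3–Pt bond captures it within the ion pair (net 1,3 shift from O to C, with no proton on oxygen to cause protodeplatination) to give acetal 8; the closest known reaction type is the platinum-catalysed carboalkoxylation of ortho-alkynylphenyl acetals, where an alpha-alkoxyalkyl group makes the same shift, while migration of an orthoester-derived dialkoxymethyl (masked formyl) group has not been shown; methanolic aqueous HCl then cleaves the acetal, the side-chain orthoformate and both MOM ethers in the same flask.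

**Compound list**
1 | dihydroconiferyl alcohol, 4-(3-hydroxypropyl)-2-methoxyphenol | COc1cc(CCCO)ccc1O | starting material
2 | 4-(3-hydroxypropyl)-2-iodo-6-methoxyphenol | COc1cc(CCCO)cc(I)c1O | intermediate
3 | 5-hydroxyvanillin, 3,4-dihydroxy-5-methoxybenzaldehyde | COc1cc(C=O)cc(O)c1O | starting material
4 | 3-methoxy-4,5-bis(methoxymethoxy)benzaldehyde | COCOc1cc(C=O)cc(OC)c1OCOC | intermediate
5 | 5-ethynyl-1-methoxy-2,3-bis(methoxymethoxy)benzene | C#Cc1cc(OC)c(OCOC)c(OCOC)c1 | intermediate
6 | 4-(3-hydroxypropyl)-2-methoxy-6-{[3-methoxy-4,5-bis(methoxymethoxy)phenyl]ethynyl}phenol | COc1cc(CCCO)cc(C#Cc2cc(OC)c(OCOC)c(OCOC)c2)c1O | intermediate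
7 | 2-(diethoxymethoxy)-5-[3-(diethoxymethoxy)propyl]-1-methoxy-3-{[3-methoxy-4,5-bis(methoxymethoxy)phenyl]ethynyl}benzene | COc1cc(CCCOC(OCC)OCC)cc(C#Cc2cc(OC)c(OCOC)c(OCOC)c2)c1OC(OCC)OCC | intermediate
8 | 3-(diethoxymethyl)-5-[3-(diethoxymethoxy)propyl]-7-methoxy-2-[3-methoxy-4,5-bis(methoxymethoxy)phenyl]-1-benzofuran | CCOC(OCC)c1c(-c2cc(OC)c(OCOC)c(OCOC)c2)oc2c(OC)cc(CCCOC(OCC)OCC)cc12 | intermediate (not isolated)
9 | Mururin C, 2-(3,4-dihydroxy-5-methoxyphenyl)-5-(3-hydroxypropyl)-7-methoxy-1-benzofuran-3-carbaldehyde | COc1cc(-c2oc3c(OC)cc(CCCO)cc3c2C=O)cc(O)c1O | target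

**Totals**
Total step count: 6. Longest linear sequence: 5 steps (steps 2, 3, 4, 5, 6 from compound 3).

**Three steps most likely to fail**

Step 6 (the proposed new step). The likely failure is protodeplatination to the 3-unsubstituted benzofuran, or ionisation of the orthoformate without C3 capture. The fallback uses known chemistry only; it sets out from compound 6 and comes back to the route at compound 9. Compound 6 is treated with I2 and NaHCO3 in MeCN at rt; this known 5-endo-dig iodocyclisation of ortho-alkynylphenols still closes the furan ring through the O1–C2 bond and gives 3-[3-iodo-7-methoxy-2-[3-methoxy-4,5-bis(methoxymethoxy)phenyl]-1-benzofuran-5-yl]propan-1-ol F1. Iodine–magnesium exchange with i-PrMgCl·LiCl (2.2 equiv, THF, −20 °C; the first equivalent deprotonates the alcohol) and quenching with DMF gives 5-(3-hydroxypropyl)-7-methoxy-2-[3-methoxy-4,5-bis(methoxymethoxy)phenyl]-1-benzofuran-3-carbaldehyde F2. MeOH/3 M aq. HCl at 45 °C removes the two MOM groups and gives 9.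

Step 5. The hindered phenol may exchange incompletely, and compound 6 (alkyne, MOM ethers) limits how hard the exchange can be pushed. The fallback changes the order of events; it sets out from compound 2 and comes back at compound 7. The robust iodophenol 2 is heated in neat HC(OEt)3 at 130 °C with distillation of ethanol to give 2-(diethoxymethoxy)-5-[3-(diethoxymethoxy)propyl]-1-iodo-3-methoxybenzene F3. F3 is then coupled with alkyne 5 under the Sonogashira conditions of step 4 (amine base, to which orthoesters are stable), giving 7 directly.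

Step 4. The free, electron-rich ortho-iodophenol may couple slowly or cyclise in part to the benzofuran. The fallback takes the phenol out of play with a protecting-group detour; it sets out from compound 2 and comes back at compound 6. Ac2O/pyridine gives 4-(3-acetoxypropyl)-2-iodo-6-methoxyphenyl acetate F4. Sonogashira coupling of F4 with 5 (PdCl2(PPh3)2, CuI, Et3N, 50 °C) gives 4-(3-acetoxypropyl)-2-methoxy-6-{[3-methoxy-4,5-bis(methoxymethoxy)phenyl]ethynyl}phenyl acetate F5. Brief methanolysis (K2CO3, MeOH, 0 °C) removes both acetates and gives 6.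

**Further compounds**
F1 | step 6 | 3-[3-iodo-7-methoxy-2-[3-methoxy-4,5-bis(methoxymethoxy)phenyl]-1-benzofuran-5-yl]propan-1-ol | COc1cc(CCCO)cc2c(I)c(-c3cc(OC)c(OCOC)c(OCOC)c3)oc12
F2 | step 6 | 5-(3-hydroxypropyl)-7-methoxy-2-[3-methoxy-4,5-bis(methoxymethoxy)phenyl]-1-benzofuran-3-carbaldehyde | COc1cc(CCCO)cc2c(C=O)c(-c3cc(OC)c(OCOC)c(OCOC)c3)oc12
F3 | step 5 | 2-(diethoxymethoxy)-5-[3-(diethoxymethoxy)propyl]-1-iodo-3-methoxybenzene | COc1cc(CCCOC(OCC)OCC)cc(I)c1OC(OCC)OCC
F4 | step 4 | 4-(3-acetoxypropyl)-2-iodo-6-methoxyphenyl acetate | COc1cc(CCCOC(C)=O)cc(I)c1OC(C)=O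
F5 | step 4 | 4-(3-acetoxypropyl)-2-methoxy-6-{[3-methoxy-4,5-bis(methoxymethoxy)phenyl]ethynyl}phenyl acetate | COc1cc(CCCOC(C)=O)cc(C#Cc2cc(OC)c(OCOC)c(OCOC)c2)c1OC(C)=O
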